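**Retrosynthetic overview**
- Target ⇒ tetramethoxy biaryl bis-ynone: both O1–C2 bonds and all four O–H bonds are made in one flask, so the two pyranone rings are closed last and together by C–O bond formation.
- Bis-ynone ⇒ biaryl dialdehyde + 2 × 4-phenyl-1-butyne (acetylide addition, then oxidation).
- Biaryl dialdehyde ⇒ 5-bromo-2,4-dimethoxybenzaldehyde + 6-bromo-2,3-dimethoxybenzaldehyde (one-flask borylation/Suzuki–Miyaura coupling).
- Ring order: both benzene rings are bought, the biaryl bond is made first, and the two 4-pyranone rings are formed simultaneously in the final step.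

Assumption: the SMILES has no stereodescriptor and no stereocentre, and the biaryl axis (flanked only by 7-OH/H on one side and the ring fusion/H on the other) is taken as freely rotating, so the target is a single achiral compound and no stereocontrol is needed.

Ring A is the 2,4-dimethoxyphenyl-derived ring (it becomes the 7-hydroxychromone unit). Ring B is the 2,3-dimethoxyphenyl-derived ring (it becomes the 8-hydroxychromone unit).

**Step 1**
Reactants: 1 5-bromo-2,4-dimethoxybenzaldehyde; 2 bis(pinacolato)diboron; 3 6-bromo-2,3-dimethoxybenzaldehyde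
Product: 5 2',3,4,4'-tetramethoxy[1,1'-biphenyl]-2,5'-dicarbaldehyde, via aryl pinacol boronate 4 (not isolated)
Conditions: 1 (1.2 equiv), 2 (1.15 equiv), Pd(dppf)Cl2 (3 mol %), KOAc (3 equiv), 1,4-dioxane, 90 °C, 3 h; then 3 (1.0 equiv), 2 M aq. K3PO4 (3 equiv), 90 °C, 12 h
Reagents that add atoms: none
Why: Miyaura borylation of the electron-rich bromide 1, followed in the same flask by Suzuki–Miyaura cross-coupling of boronate 4 with the ortho-formyl-activated bromide 3, makes a biaryl bond with only two ortho substituents around it; the aldehydes and methyl ethers tolerate KOAc and aqueous K3PO4, 1 is kept in slight excess over 2 so no diboron is left to borylate 3, and no stereocentre is formed.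

**Step 2**
Reactants: 5 2',3,4,4'-tetramethoxy[1,1'-biphenyl]-2,5'-dicarbaldehyde; 6 4-phenyl-1-butyne; 7 n-butyllithium
Product: 9 1,1'-(2',3,4,4'-tetramethoxy[1,1'-biphenyl]-2,5'-diyl)bis(5-phenylpent-2-yn-1-ol) (mixture of diastereomers), via lithium acetylide 8 (not isolated)
Conditions: 6 (2.8 equiv), 7 (2.6 equiv), THF, −78 °C, 30 min; then 5, −78 → 0 °C, 2 h; sat. aq. NH4Cl
Reagents that add atoms: none
Why: Alkynylation (1,2-addition of lithium acetylide 8 to both aromatic aldehydes) is fast at −78 °C even at the doubly flanked aldehyde of ring B; the two carbinol stereocentres form without control, the diastereomer mixture is used as such, and both centres are erased in step 3.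

**Step 3**
Reactants: 9 1,1'-(2',3,4,4'-tetramethoxy[1,1'-biphenyl]-2,5'-diyl)bis(5-phenylpent-2-yn-1-ol)
Product: 10 1,1'-(2',3,4,4'-tetramethoxy[1,1'-biphenyl]-2,5'-diyl)bis(5-phenylpent-2-yn-1-one)
Conditions: Dess–Martin periodinane (2.6 equiv), CH2Cl2, 0 °C → rt, 1 h
Reagents that add atoms: none
Why: Dess–Martin oxidation converts both secondary benzylic–propargylic alcohols to ynones under neutral, non-basic conditions, so the propargylic CH2 groups do not isomerise to allenes, the methyl ethers are untouched, and both stereocentres disappear.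

**Step 4**
Reactants: 10 1,1'-(2',3,4,4'-tetramethoxy[1,1'-biphenyl]-2,5'-diyl)bis(5-phenylpent-2-yn-1-one); 11 hydrogen bromide
Product: 14 7-hydroxy-6-[8-hydroxy-4-oxo-2-(2-phenylethyl)-4H-chromen-5-yl]-2-(2-phenylethyl)-4H-chromen-4-one (target), via bis(bromoenone) 12 (not isolated), via bis-chromone dimethyl ether 13 (not isolated)
Conditions: 33% HBr in AcOH (excess), N2, 25 °C, 1 h, then 70 °C, 2 h; then 48% aq. HBr added, reflux (ca. 120 °C), 10 h; poured onto ice water
Reagents that add atoms: none
Why: Proposed new method: a proton/bromide-relayed double demethylative 6-endo oxa-cyclisation merged with global O-demethylation — HBr adds in conjugate fashion to each O-protonated ynone to give β-bromo enone 12; the neighbouring methoxy oxygen attacks the β-carbon (6-endo addition–elimination with loss of bromide, forming the O1–C2 bond of each pyranone) to give an O-methyl chromenylium oxonium ion, which bromide dealkylates by SN2 (MeBr) to chromone 13; at reflux the same reagent cleaves the two remaining aryl methyl ethers; acid conditions favour 6-endo over 5-exo (aurone) closure because only the β-carbon is electrophilic; the closest known reaction types are the ICl-induced demethylative iodocyclisation of 2-methoxyaryl ynones (which gives 3-iodochromones), the strong-acid-promoted 6-endo cyclisation of 2-hydroxyaryl ynones, and the classical HBr/AcOH demethylative cyclodehydration of 2-methoxyaryl 1,3-diketones, whereas, to my knowledge, a hydrogen-halide-triggered closure of a methoxyaryl ynone to a C3-unsubstituted chromone, run twice on one biaryl and coupled with deprotection in one flask, has not been shown; no stereocentre is formed.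

**Compound list**
1 | 5-bromo-2,4-dimethoxybenzaldehyde | COc1cc(OC)c(Br)cc1C=O | starting material
2 | bis(pinacolato)diboron | CC1(C)OB(OC1(C)C)B1OC(C)(C)C(C)(C)O1 | starting material
3 | 6-bromo-2,3-dimethoxybenzaldehyde | COc1ccc(Br)c(C=O)c1OC | starting material
4 | 2,4-dimethoxy-5-(4,4,5,5-tetramethyl-1,3,2-dioxaborolan-2-yl)benzaldehyde | COc1cc(OC)c(B2OC(C)(C)C(C)(C)O2)cc1C=O | intermediate
5 | 2',3,4,4'-tetramethoxy[1,1'-biphenyl]-2,5'-dicarbaldehyde | COc1cc(OC)c(-c2ccc(OC)c(OC)c2C=O)cc1C=O | intermediate
6 | 4-phenyl-1-butyne | C#CCCc1ccccc1 | starting material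
7 | n-butyllithium | [Li]CCCC | starting material
8 | lithium 4-phenylbut-1-yn-1-ide | [Li+].[C-]#CCCc1ccccc1 | intermediate
9 | 1,1'-(2',3,4,4'-tetramethoxy[1,1'-biphenyl]-2,5'-diyl)bis(5-phenylpent-2-yn-1-ol), mixture of diastereomers | COc1cc(OC)c(-c2ccc(OC)c(OC)c2C(O)C#CCCc3ccccc3)cc1C(O)C#CCCc4ccccc4 | intermediate
10 | 1,1'-(2',3,4,4'-tetramethoxy[1,1'-biphenyl]-2,5'-diyl)bis(5-phenylpent-2-yn-1-one) | COc1cc(OC)c(-c2ccc(OC)c(OC)c2C(=O)C#CCCc3ccccc3)cc1C(=O)C#CCCc4ccccc4 | intermediate
11 | hydrogen bromide | Br | starting material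
12 | 1,1'-(2',3,4,4'-tetramethoxy[1,1'-biphenyl]-2,5'-diyl)bis(3-bromo-5-phenylpent-2-en-1-one), E/Z mixture | COc1cc(OC)c(-c2ccc(OC)c(OC)c2C(=O)C=C(Br)CCc3ccccc3)cc1C(=O)C=C(Br)CCc4ccccc4 | intermediate
13 | 7-methoxy-6-[8-methoxy-4-oxo-2-(2-phenylethyl)-4H-chromen-5-yl]-2-(2-phenylethyl)-4H-chromen-4-one | O=c1cc(CCc2ccccc2)oc2cc(OC)c(-c3ccc(OC)c4oc(CCc5ccccc5)cc(=O)c34)cc12 | intermediate
14 | 7-hydroxy-6-[8-hydroxy-4-oxo-2-(2-phenylethyl)-4H-chromen-5-yl]-2-(2-phenylethyl)-4H-chromen-4-one (CNP0279305.0) | O=c1cc(CCc2ccccc2)oc2cc(O)c(-c3ccc(O)c4oc(CCc5ccccc5)cc(=O)c34)cc12 | target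

**Totals**
Total step count: 4. Longest linear sequence: 4 steps (from 1 or 3 to 14).

**Steps most likely to fail**

Step 4 (the proposed new cascade) could stall at partly closed or partly demethylated material, or the ynones could degrade in hot acid. The fallback uses only known chemistry and sets out from 10. Diethylamine (EtOH, rt) adds to both ynones to give the bis-enaminone 1,1'-(2',3,4,4'-tetramethoxy[1,1'-biphenyl]-2,5'-diyl)bis[3-(diethylamino)-5-phenylpent-2-en-1-one] F4. BBr3 (CH2Cl2, −78 °C → rt) then cleaves all four methyl ethers. Warming with dilute HCl in MeOH lets each freed ortho-hydroxyl displace diethylamine (the established enaminone-to-chromone closure). This comes back to the route at 14.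

Step 1 (one-flask borylation/coupling) could suffer protodeboronation of the electron-rich ortho-methoxy boronate or scrambling of the two bromides. The fallback sets out from 1 and changes the organometallic partner. Stannylation with hexabutylditin and Pd(PPh3)4 (toluene, 110 °C) gives the isolable 2,4-dimethoxy-5-(tributylstannyl)benzaldehyde F1. Stille coupling of F1 with 3 (Pd(PPh3)4, CuI, CsF, DMF, 60 °C) comes back to the route at 5.

Step 2 (double alkynylation) could stop at mono-adducts because the ring B aldehyde sits between a methoxy group and the biaryl bond. The fallback sets out from 5 and moves to the acid oxidation level. Pinnick oxidation (NaClO2, NaH2PO4, 2-methyl-2-butene, t-BuOH/H2O) gives 2',3,4,4'-tetramethoxy[1,1'-biphenyl]-2,5'-dicarboxylic acid F2. Oxalyl chloride with catalytic DMF (CH2Cl2) gives 2',3,4,4'-tetramethoxy[1,1'-biphenyl]-2,5'-dicarbonyl dichloride F3. Acyl Sonogashira coupling of F3 with 6 (PdCl2(PPh3)2, CuI, Et3N, THF, rt) comes back to the route at 10, so step 3 is no longer needed.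

**Further compounds**
F1 | step 1 | 2,4-dimethoxy-5-(tributylstannyl)benzaldehyde | CCCC[Sn](CCCC)(CCCC)c1cc(C=O)c(OC)cc1OC
F2 | step 2 | 2',3,4,4'-tetramethoxy[1,1'-biphenyl]-2,5'-dicarboxylic acid | COc1cc(OC)c(-c2ccc(OC)c(OC)c2C(=O)O)cc1C(=O)O
F3 | step 2 | 2',3,4,4'-tetramethoxy[1,1'-biphenyl]-2,5'-dicarbonyl dichloride | COc1cc(OC)c(-c2ccc(OC)c(OC)c2C(=O)Cl)cc1C(=O)Cl
F4 | step 4 | 1,1'-(2',3,4,4'-tetramethoxy[1,1'-biphenyl]-2,5'-diyl)bis[3-(diethylamino)-5-phenylpent-2-en-1-one] | CCN(CC)C(CCc1ccccc1)=CC(=O)c1cc(-c2ccc(OC)c(OC)c2C(=O)C=C(CCc3ccccc3)N(CC)CC)c(OC)cc1OC
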